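**Retrosynthetic overview**
1. The target is the threo (7S,8S) 8-O-4' neolignan. The last operations remove the O3' benzyl group, the C7' dioxolane and the C9' silyl ether; C9 comes from reductive cleavage of an acyl oxazolidinone.
2. The C7–C8 bond and both stereocentres come from an Evans syn glycolate aldol between the ring B aryloxyacetyl (R)-oxazolidinone and 3,4-dimethoxybenzaldehyde (ring A).
3. The O4'–C8 bond comes from a Williamson reaction of the ring B phenol with a bromoacetyl imide. The C7' ketone comes from DDQ oxidation through the para-quinone methide of the free O4' phenol, and C9'–OH from hydroboration of an allyl group.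
4. Feature used: in ring B the two carbons flanking C4'–O4' (C3' and C5') both carry oxygen, so an allyl group on O4' can only come to rest at C1', para to O4', which is where C7'–C9' sit. A para-Claisen rearrangement (Claisen, then Cope) of 2-(allyloxy)-1-(benzyloxy)-3-methoxybenzene forms C1'–C7' and frees O4'–H.
5. No ring is formed in the route: ring A is bought as 3,4-dimethoxybenzaldehyde and ring B as o-vanillin (allylation, Baeyer–Villiger oxidation, benzylation).

Key step: step 4

Remark: neolignan numbering is used (ring A = 3,4-dimethoxyphenyl on C7, chain C7–C9; ring B primed, chain C7'–C9'); the target SMILES corresponds to the (7S,8S), threo isomer.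

**Step 1**
Reactants: 1 2-hydroxy-3-methoxybenzaldehyde (o-vanillin); 2 allyl bromide
Product: 3 2-(allyloxy)-3-methoxybenzaldehyde
Conditions: K2CO3, DMF, rt
Reagents that add atoms: none
Why: Williamson etherification, in which the phenoxide of 1 should displace bromide from the allylic halide cleanly.

**Step 2**
Reactants: 3 2-(allyloxy)-3-methoxybenzaldehyde
Product: 5 2-(allyloxy)-3-methoxyphenol, via 2-(allyloxy)-3-methoxyphenyl formate 4 (not isolated)
Conditions: mCPBA, CH2Cl2, 0 °C to rt; aqueous NaHCO3/Na2S2O3 wash; then K2CO3 (cat.), MeOH, rt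
Reagents that add atoms: mCPBA, O=C(OO)c1cccc(Cl)c1
Why: Baeyer–Villiger (Dakin-type) oxidation, in which the electron-rich aryl group migrates to give the formate that methanolysis cleaves, while the monosubstituted alkene should be epoxidised far more slowly.

**Step 3**
Reactants: 5 2-(allyloxy)-3-methoxyphenol; 6 benzyl bromide
Product: 7 2-(allyloxy)-1-(benzyloxy)-3-methoxybenzene
Conditions: K2CO3, DMF, 50 °C
Reagents that add atoms: none
Why: Williamson benzylation of the only free phenol, which installs a second oxygen substituent ortho to the allyl ether that withstands heat and base.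

**Step 4**
Reactants: 7 2-(allyloxy)-1-(benzyloxy)-3-methoxybenzene
Product: 11 4-allyl-2-(benzyloxy)-6-methoxyphenol, via 6-allyl-6-methoxy ortho-dienone 8 (not isolated), via 6-allyl-6-benzyloxy ortho-dienone 9 (not isolated), via 4-allyl para-dienone 10 (not isolated)
Conditions: PhNEt2 (degassed), 200 °C, sealed tube, Ar
Reagents that add atoms: none
Why: Aromatic para-Claisen rearrangement: a first [3,3] shift moves the allyl group from O4' to either flanking carbon (C5' bearing OMe gives 8, C3' bearing OBn gives 9), and because that carbon has no hydrogen the 6,6-disubstituted cyclohexa-2,4-dienone cannot enolise. A Cope [3,3] shift then carries the allyl group on to C1' to give the cross-conjugated dienone 10, whose tautomerisation to phenol 11 drives the sequence. The closest known reaction is the thermal conversion of allyl 2,6-dimethoxyphenyl ether into 4-allyl-2,6-dimethoxyphenol. No ring is closed and no stereocentre is formed; the one skeletal bond made is C1'–C7'. The step needs para regioselectivity, which the two oxygen-bearing ortho carbons enforce, and both dienones 8 and 9 should funnel into the same para-dienone. The aryl benzyl and methyl ethers are expected to survive this temperature in a basic, oxygen-free medium.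

**Step 5**
Reactants: 11 4-allyl-2-(benzyloxy)-6-methoxyphenol
Product: 13 3-[3-(benzyloxy)-4-hydroxy-5-methoxyphenyl]propan-1-ol, via bis(9-BBN) adduct 12 (not isolated)
Conditions: 9-BBN (2.5 equiv), THF, 0 °C to rt; then 3 M NaOH, 30% H2O2, 0 °C
Reagents that add atoms: hydrogen peroxide, OO
Why: Brown hydroboration–oxidation, in which 9-BBN should place boron on the terminal carbon C9' (a further equivalent being consumed by the phenol O–H) and alkaline peroxide converts the C–B bond into C–OH and hydrolyses the aryl borinate.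

**Step 6**
Reactants: 13 3-[3-(benzyloxy)-4-hydroxy-5-methoxyphenyl]propan-1-ol
Product: 14 2-(benzyloxy)-4-[3-(tert-butyldimethylsilyloxy)propyl]-6-methoxyphenol
Conditions: TBSCl (1.05 equiv), imidazole, CH2Cl2, 0 °C
Reagents that add atoms: tert-butyldimethylsilyl chloride (TBSCl), CC(C)(C)[Si](C)(C)Cl
Why: Chemoselective silylation, in which the unhindered primary alcohol should react ahead of the phenol that is flanked and hydrogen-bonded by two alkoxy groups.

**Step 7**
Reactants: 14 2-(benzyloxy)-4-[3-(tert-butyldimethylsilyloxy)propyl]-6-methoxyphenol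
Product: 17 1-[3-(benzyloxy)-4-hydroxy-5-methoxyphenyl]-3-(tert-butyldimethylsilyloxy)propan-1-one, via para-quinone methide 15 (not isolated), via benzylic alcohol 16 (not isolated)
Conditions: DDQ (2.2 equiv), 1,4-dioxane/H2O, rt
Reagents that add atoms: water, O
Why: DDQ oxidation of a para-alkylphenol, in which hydride abstraction from C7' gives para-quinone methide 15, water adds at C7' to give 16, and a second equivalent of DDQ oxidises this para-hydroxybenzylic alcohol to the aryl ketone; the free O4' phenol released in step 4 is what singles out C7' over the OCH2Ph methylene.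

**Step 8**
Reactants: 18 (R)-4-benzyloxazolidin-2-one; 19 bromoacetyl bromide
Product: 20 (R)-4-benzyl-3-(2-bromoacetyl)oxazolidin-2-one
Conditions: n-BuLi, THF, −78 °C; then 19, −78 °C
Reagents that add atoms: none
Why: N-acylation of the lithiated oxazolidinone by the acyl bromide, which should be much faster than displacement at the CH2Br carbon at low temperature.

**Step 9**
Reactants: 17 1-[3-(benzyloxy)-4-hydroxy-5-methoxyphenyl]-3-(tert-butyldimethylsilyloxy)propan-1-one; 20 (R)-4-benzyl-3-(2-bromoacetyl)oxazolidin-2-one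
Product: 21 (R)-4-benzyl-3-(2-{2-(benzyloxy)-4-[3-(tert-butyldimethylsilyloxy)propanoyl]-6-methoxyphenoxy}acetyl)oxazolidin-2-one
Conditions: K2CO3, MeCN, rt
Reagents that add atoms: none
Why: Williamson etherification, in which the acidic para-acylphenoxide should displace bromide from the activated α-bromo imide, while carbonate in MeCN is too weak to enolise the aryl ketone and expel the β-silyloxy group.

**Step 10**
Reactants: 21 (as named in step 9)
Product: 22 (R)-4-benzyl-3-[2-(2-(benzyloxy)-4-{2-[2-(tert-butyldimethylsilyloxy)ethyl]-1,3-dioxolan-2-yl}-6-methoxyphenoxy)acetyl]oxazolidin-2-one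
Conditions: (TMSOCH2)2, TMSOTf (cat.), CH2Cl2, −78 to −20 °C; pyridine quench
Reagents that add atoms: 1,2-bis(trimethylsilyloxy)ethane, C[Si](C)(C)OCCO[Si](C)(C)C
Why: Noyori ketalisation under aprotic low-temperature conditions should mask the C7' ketone, which would otherwise be enolised by Bu2BOTf (with loss of the β-oxygen) and reduced by LiBH4, without touching the silyl ether or the imide.

**Step 11**
Reactants: 22 (as named in step 10); 23 3,4-dimethoxybenzaldehyde
Product: 26 (R)-4-benzyl-3-[(2R,3S)-2-(2-(benzyloxy)-4-{2-[2-(tert-butyldimethylsilyloxy)ethyl]-1,3-dioxolan-2-yl}-6-methoxyphenoxy)-3-(3,4-dimethoxyphenyl)-3-hydroxypropanoyl]oxazolidin-2-one, via Z-boron enolate 24 (not isolated), via boron aldolate 25 (not isolated)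
Conditions: Bu2BOTf, iPr2NEt, CH2Cl2, −78 to 0 °C; then 23, −78 to 0 °C; pH 7 buffer, MeOH, 30% H2O2, 0 °C
Reagents that add atoms: none
Why: Evans syn glycolate aldol, in which the Z-dibutylboron enolate 24 reacts through a Zimmerman–Traxler chair on the enolate face left open by the (R)-4-benzyl group, so that C8 and C7 are set together as the (2R,3S) syn adduct that corresponds to (7S,8S), threo, after reduction.

**Step 12**
Reactants: 26 (as named in step 11)
Product: 27 (1S,2S)-2-(2-(benzyloxy)-4-{2-[2-(tert-butyldimethylsilyloxy)ethyl]-1,3-dioxolan-2-yl}-6-methoxyphenoxy)-1-(3,4-dimethoxyphenyl)propane-1,3-diol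
Conditions: LiBH4, H2O (1 equiv), Et2O/THF, 0 °C
Reagents that add atoms: none
Why: Reductive cleavage of the acyl oxazolidinone by LiBH4 should turn the exocyclic carbonyl into the C9 primary alcohol and release the auxiliary without touching C7 or C8 (the C8 descriptor changes from R to S only through the priority change).

**Step 13**
Reactants: 27 (as named in step 12)
Product: 28 1-{3-(benzyloxy)-4-[(1S,2S)-1-(3,4-dimethoxyphenyl)-1,3-dihydroxypropan-2-yl]oxy-5-methoxyphenyl}-3-hydroxypropan-1-one
Conditions: 1 M HCl, THF, rt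
Reagents that add atoms: water, O
Why: Acid-catalysed hydrolysis, in which the electron-rich aryl dioxolane and the primary silyl ether should cleave under conditions too mild to ionise the C7 benzylic alcohol or dehydrate the β-hydroxy ketone.

**Step 14**
Reactants: 28 (as named in step 13)
Product: 29 1-{4-[(1S,2S)-1-(3,4-dimethoxyphenyl)-1,3-dihydroxypropan-2-yl]oxy-3-hydroxy-5-methoxyphenyl}-3-hydroxypropan-1-one (target)
Conditions: H2 (1 atm), 10% Pd/C, EtOAc, rt, stopped at one equivalent of H2
Reagents that add atoms: none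
Why: Hydrogenolysis of the aryl benzyl ether over Pd/C under neutral conditions is expected to be much faster than reduction of the aryl ketone or cleavage of the secondary benzylic alcohol.

**Compound list**
1 | 2-hydroxy-3-methoxybenzaldehyde (o-vanillin) | O=Cc1cccc(OC)c1O | starting material
2 | allyl bromide | C=CCBr | starting material
3 | 2-(allyloxy)-3-methoxybenzaldehyde | C=CCOc1c(C=O)cccc1OC | intermediate
4 | 2-(allyloxy)-3-methoxyphenyl formate | C=CCOc1c(OC=O)cccc1OC | intermediate
5 | 2-(allyloxy)-3-methoxyphenol | C=CCOc1c(O)cccc1OC | intermediate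
6 | benzyl bromide | BrCc1ccccc1 | starting material
7 | 2-(allyloxy)-1-(benzyloxy)-3-methoxybenzene | C=CCOc1c(OCc2ccccc2)cccc1OC | intermediate
8 | 6-allyl-2-(benzyloxy)-6-methoxycyclohexa-2,4-dien-1-one (racemic) | O=C1C(OCc2ccccc2)=CC=CC1(CC=C)OC | intermediate
9 | 6-allyl-6-(benzyloxy)-2-methoxycyclohexa-2,4-dien-1-one (racemic) | O=C1C(OC)=CC=CC1(CC=C)OCc1ccccc1 | intermediate
10 | 4-allyl-2-(benzyloxy)-6-methoxycyclohexa-2,5-dien-1-one | O=C1C(OCc2ccccc2)=CC(CC=C)C=C1OC | intermediate
11 | 4-allyl-2-(benzyloxy)-6-methoxyphenol | C=CCc1cc(OC)c(O)c(OCc2ccccc2)c1 | intermediate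
12 | 9-{3-[3-(benzyloxy)-4-(9-borabicyclo[3.3.1]nonan-9-yloxy)-5-methoxyphenyl]propyl}-9-borabicyclo[3.3.1]nonane | COc1cc(CCCB2C3CCCC2CCC3)cc(OCc2ccccc2)c1OB1C2CCCC1CCC2 | intermediate
13 | 3-[3-(benzyloxy)-4-hydroxy-5-methoxyphenyl]propan-1-ol | OCCCc1cc(OC)c(O)c(OCc2ccccc2)c1 | intermediate
14 | 2-(benzyloxy)-4-[3-(tert-butyldimethylsilyloxy)propyl]-6-methoxyphenol | CC(C)(C)[Si](C)(C)OCCCc1cc(OC)c(O)c(OCc2ccccc2)c1 | intermediate
15 | 2-(benzyloxy)-4-[3-(tert-butyldimethylsilyloxy)propylidene]-6-methoxycyclohexa-2,5-dien-1-one | CC(C)(C)[Si](C)(C)OCCC=C1C=C(OC)C(=O)C(OCc2ccccc2)=C1 | intermediate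
16 | 2-(benzyloxy)-4-[3-(tert-butyldimethylsilyloxy)-1-hydroxypropyl]-6-methoxyphenol (racemic) | CC(C)(C)[Si](C)(C)OCCC(O)c1cc(OC)c(O)c(OCc2ccccc2)c1 | intermediate
17 | 1-[3-(benzyloxy)-4-hydroxy-5-methoxyphenyl]-3-(tert-butyldimethylsilyloxy)propan-1-one | CC(C)(C)[Si](C)(C)OCCC(=O)c1cc(OC)c(O)c(OCc2ccccc2)c1 | intermediate
18 | (R)-4-benzyloxazolidin-2-one | O=C1N[C@H](Cc2ccccc2)CO1 | starting material
19 | bromoacetyl bromide | BrCC(Br)=O | starting material
20 | (R)-4-benzyl-3-(2-bromoacetyl)oxazolidin-2-one | O=C(CBr)N1[C@H](Cc2ccccc2)COC1=O | intermediate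
21 | (R)-4-benzyl-3-(2-{2-(benzyloxy)-4-[3-(tert-butyldimethylsilyloxy)propanoyl]-6-methoxyphenoxy}acetyl)oxazolidin-2-one | CC(C)(C)[Si](C)(C)OCCC(=O)c1cc(OC)c(OCC(=O)N2[C@H](Cc3ccccc3)COC2=O)c(OCc2ccccc2)c1 | intermediate
22 | (R)-4-benzyl-3-[2-(2-(benzyloxy)-4-{2-[2-(tert-butyldimethylsilyloxy)ethyl]-1,3-dioxolan-2-yl}-6-methoxyphenoxy)acetyl]oxazolidin-2-one | CC(C)(C)[Si](C)(C)OCCC1(OCCO1)c1cc(OC)c(OCC(=O)N2[C@H](Cc3ccccc3)COC2=O)c(OCc2ccccc2)c1 | intermediate
23 | 3,4-dimethoxybenzaldehyde | COc1ccc(C=O)cc1OC | starting material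
24 | Z-dibutylboron enolate of 22 (aryloxy group cis to the O–B oxygen) | CCCCB(CCCC)O/C(=C\Oc1c(OC)cc(C2(CCO[Si](C)(C)C(C)(C)C)OCCO2)cc1OCc1ccccc1)N1[C@H](Cc2ccccc2)COC1=O | intermediate
25 | O-dibutylboryl aldolate of 26 | COc1ccc([C@H](OB(CCCC)CCCC)[C@H](C(=O)N2[C@H](Cc3ccccc3)COC2=O)Oc2c(OC)cc(C3(CCO[Si](C)(C)C(C)(C)C)OCCO3)cc2OCc2ccccc2)cc1OC | intermediate
26 | (R)-4-benzyl-3-[(2R,3S)-2-(2-(benzyloxy)-4-{2-[2-(tert-butyldimethylsilyloxy)ethyl]-1,3-dioxolan-2-yl}-6-methoxyphenoxy)-3-(3,4-dimethoxyphenyl)-3-hydroxypropanoyl]oxazolidin-2-one | COc1ccc([C@H](O)[C@H](C(=O)N2[C@H](Cc3ccccc3)COC2=O)Oc2c(OC)cc(C3(CCO[Si](C)(C)C(C)(C)C)OCCO3)cc2OCc2ccccc2)cc1OC | intermediate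
27 | (1S,2S)-2-(2-(benzyloxy)-4-{2-[2-(tert-butyldimethylsilyloxy)ethyl]-1,3-dioxolan-2-yl}-6-methoxyphenoxy)-1-(3,4-dimethoxyphenyl)propane-1,3-diol | COc1ccc([C@H](O)[C@H](CO)Oc2c(OC)cc(C3(CCO[Si](C)(C)C(C)(C)C)OCCO3)cc2OCc2ccccc2)cc1OC | intermediate
28 | 1-{3-(benzyloxy)-4-[(1S,2S)-1-(3,4-dimethoxyphenyl)-1,3-dihydroxypropan-2-yl]oxy-5-methoxyphenyl}-3-hydroxypropan-1-one | COc1ccc([C@H](O)[C@H](CO)Oc2c(OC)cc(C(=O)CCO)cc2OCc2ccccc2)cc1OC | intermediate
29 | 1-{4-[(1S,2S)-1-(3,4-dimethoxyphenyl)-1,3-dihydroxypropan-2-yl]oxy-3-hydroxy-5-methoxyphenyl}-3-hydroxypropan-1-one, (7S,8S), threo | COc1ccc([C@H](O)[C@H](CO)Oc2c(O)cc(C(=O)CCO)cc2OC)cc1OC | target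

**Step count**
Total: 14 steps. Longest linear sequence: 13 steps (steps 1–7 and 9–14; step 8 is a one-step branch).

**Steps most likely to fail**

Step 7 (DDQ oxidation). The quinone methide may tautomerise to the conjugated alkene, or be oxidised further, faster than water adds at C7'. Fallback, setting out from 14: the tautomerisation is made the intended course and the oxygen is brought in by alkene hydration instead of by capture of the quinone methide. DDQ (1 equiv) in dry 1,4-dioxane should give 2-(benzyloxy)-4-[(E)-3-(tert-butyldimethylsilyloxy)prop-1-en-1-yl]-6-methoxyphenol F3. Oxymercuration–demercuration (Hg(OAc)2, THF/H2O; then NaBH4, NaOH) should place the hydroxyl on C7', the carbon stabilised by the para-hydroxyaryl group and remote from the allylic oxygen, to give benzylic alcohol 16. MnO2 in CH2Cl2 then oxidises 16 to 17, where the route is rejoined.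

Step 11 (Evans aldol). The aryl dioxolane may be ionised by Bu2BOTf, the hindered aryloxyacetyl imide may enolise incompletely, or facial and syn selectivity may erode. Fallback, setting out from 17: both stereocentres are set by reduction instead of by C–C bond formation.
- Alkylation with ethyl bromoacetate (K2CO3, MeCN) gives ethyl 2-{2-(benzyloxy)-4-[3-(tert-butyldimethylsilyloxy)propanoyl]-6-methoxyphenoxy}acetate F4.
- Noyori ketalisation as in step 10 gives ethyl 2-(2-(benzyloxy)-4-{2-[2-(tert-butyldimethylsilyloxy)ethyl]-1,3-dioxolan-2-yl}-6-methoxyphenoxy)acetate F5.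
- Crossed Claisen acylation (LiN(SiMe3)2, 2.2 equiv, THF, −78 °C; then 3,4-dimethoxybenzoyl chloride) gives the racemic, configurationally labile ethyl 2-(aryloxy)-3-(3,4-dimethoxyphenyl)-3-oxopropanoate F6.
- Asymmetric transfer hydrogenation with dynamic kinetic resolution (RuCl(p-cymene)[(R,R)-TsDPEN], HCO2H/Et3N, CH2Cl2) is expected, by analogy with α-alkoxy β-keto esters, to give the syn product ethyl (2R,3S)-2-(aryloxy)-3-(3,4-dimethoxyphenyl)-3-hydroxypropanoate F7. The ligand enantiomer is chosen on the aryl-ketone model, and the mirror-image catalyst would be used should the sense prove opposite.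
- LiBH4 reduction of the ester returns to the route at 27.

Step 4 (para-Claisen). At 200 °C the benzyl ether may cleave or migrate, or the dienones may be diverted before the allyl group reaches C1'. Fallback, setting out from 7: the C1'–C7' bond is made by cross-coupling instead of by sigmatropic shift. Deallylation (Pd(PPh3)4 cat., morpholine, THF) gives 2-(benzyloxy)-6-methoxyphenol F1. Bromination para to the hydroxyl (NBS, CH2Cl2, −40 °C) gives 4-bromo-2-(benzyloxy)-6-methoxyphenol F2. Stille coupling with allyltributylstannane (Pd(PPh3)4, toluene, 100 °C) returns to the route at 11.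

**Further compounds**
F1 | step 4 | 2-(benzyloxy)-6-methoxyphenol | COc1cccc(OCc2ccccc2)c1O
F2 | step 4 | 4-bromo-2-(benzyloxy)-6-methoxyphenol | COc1cc(Br)cc(OCc2ccccc2)c1O
F3 | step 7 | 2-(benzyloxy)-4-[(E)-3-(tert-butyldimethylsilyloxy)prop-1-en-1-yl]-6-methoxyphenol | CC(C)(C)[Si](C)(C)OC/C=C/c1cc(OC)c(O)c(OCc2ccccc2)c1
F4 | step 11 | ethyl 2-{2-(benzyloxy)-4-[3-(tert-butyldimethylsilyloxy)propanoyl]-6-methoxyphenoxy}acetate | CCOC(=O)COc1c(OC)cc(C(=O)CCO[Si](C)(C)C(C)(C)C)cc1OCc1ccccc1
F5 | step 11 | ethyl 2-(2-(benzyloxy)-4-{2-[2-(tert-butyldimethylsilyloxy)ethyl]-1,3-dioxolan-2-yl}-6-methoxyphenoxy)acetate | CCOC(=O)COc1c(OC)cc(C2(CCO[Si](C)(C)C(C)(C)C)OCCO2)cc1OCc1ccccc1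
F6 | step 11 | ethyl 2-(2-(benzyloxy)-4-{2-[2-(tert-butyldimethylsilyloxy)ethyl]-1,3-dioxolan-2-yl}-6-methoxyphenoxy)-3-(3,4-dimethoxyphenyl)-3-oxopropanoate (racemic) | CCOC(=O)C(Oc1c(OC)cc(C2(CCO[Si](C)(C)C(C)(C)C)OCCO2)cc1OCc1ccccc1)C(=O)c1ccc(OC)c(OC)c1
F7 | step 11 | ethyl (2R,3S)-2-(2-(benzyloxy)-4-{2-[2-(tert-butyldimethylsilyloxy)ethyl]-1,3-dioxolan-2-yl}-6-methoxyphenoxy)-3-(3,4-dimethoxyphenyl)-3-hydroxypropanoate | COc1ccc([C@H](O)[C@H](C(=O)OCC)Oc2c(OC)cc(C3(CCO[Si](C)(C)C(C)(C)C)OCCO3)cc2OCc2ccccc2)cc1OC
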